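**Plan**
1. Retrosynthesis: the phenol is first masked as its acetate. Then both bonds at the ester carbonyl carbon are cut together, C(=O)–CH2 and C(=O)–O(hexacosyl), which leads back to 4-acetoxystyrene, carbon monoxide and hexacosan-1-ol.
2. Enabling feature: the ester carbonyl carbon sits between the α-methylene of the 2-arylethyl chain and the oxygen of the C26 chain. It is therefore a one-carbon unit that CO can supply, and the para-oxygenated benzene ring (the only ring) is bought with its vinyl group in place.
3. Forward order: no ring is formed. Step 1 joins the whole chain (arylethyl–C(=O)–O–hexacosyl) in one operation and step 2 removes the acetate.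
4. Stereochemistry: the target has no stereocentre and no double-bond geometry. The only selectivity to set is linear versus branched carbonylation, which the bulky diphosphine controls.

Key step: step 1

Remark: carbon monoxide is counted as a numbered building block (3) because its carbon and oxygen both end up in the target.

**Step 1**
Reactants: 1 4-acetoxystyrene (4-ethenylphenyl acetate, 1.2 equiv); 2 hexacosan-1-ol (1.0 equiv); 3 carbon monoxide
Product: 4 hexacosyl 3-(4-acetoxyphenyl)propanoate
Conditions: Pd(OAc)2 (1 mol%), 1,2-bis(di-tert-butylphosphinomethyl)benzene (4 mol%), MeSO3H (8 mol%), CO (30 bar), toluene, 80 °C, autoclave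
Reagents that add atoms: carbon monoxide (compound 3), [C-]#[O+]
Why: This is a hydroalkoxycarbonylation (hydroesterification) running through the hydride cycle: MeSO3H turns the diphosphine complex into a cationic divalent palladium hydride, which adds across the vinyl group of 1; CO then inserts into the Pd–alkyl bond, and hexacosanol 2 cleaves the acylpalladium species to release ester 4 and return the hydride. The closest known reaction type is the linear-selective methoxycarbonylation of styrenes and other alkenes with Pd(OAc)2, this same diphosphine and a sulfonic acid, run here with one equivalent of a long-chain primary alcohol in toluene instead of methanol as solvent. No ring closes and no stereocentre is created, so the only selectivity needed is linear over branched: hydride addition is reversible, the benzylic palladium alkyl is too crowded between the four tert-butyl groups to be carbonylated and alcoholysed at a useful rate, and only the 2-arylethyl palladium species goes forward. The para-acetoxy group is a weaker donor than a free or alkylated phenol oxygen, which should slow proton-initiated cationic oligomerisation of the styrene, and the radical stabiliser supplied with the monomer is left in. Keeping the acid at a few mol% and the alcohol at one equivalent in toluene should keep acid-catalysed acyl transfer from the aryl acetate to 2 slow relative to carbonylation, and any product that does lose its acetate is simply target 5 formed early.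

**Step 2**
Reactants: 4 hexacosyl 3-(4-acetoxyphenyl)propanoate
Product: 5 hexacosyl 3-(4-hydroxyphenyl)propanoate
Conditions: pyrrolidine (2 equiv), THF, rt; dilute aqueous HCl wash
Reagents that add atoms: none
Why: This is a chemoselective aminolysis (acyl transfer to a secondary amine): the aryl acetate is an activated ester with a phenoxide leaving group and should be cleaved by pyrrolidine at room temperature, whereas the unactivated hexacosyl ester does not undergo uncatalysed aminolysis under these conditions.

**Compound list**
1 | 4-acetoxystyrene (4-ethenylphenyl acetate) | C=Cc1ccc(OC(C)=O)cc1 | starting material
2 | hexacosan-1-ol | CCCCCCCCCCCCCCCCCCCCCCCCCCO | starting material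
3 | carbon monoxide | [C-]#[O+] | starting material
4 | hexacosyl 3-(4-acetoxyphenyl)propanoate | CCCCCCCCCCCCCCCCCCCCCCCCCCOC(=O)CCc1ccc(OC(C)=O)cc1 | intermediate
5 | hexacosyl 3-(4-hydroxyphenyl)propanoate | CCCCCCCCCCCCCCCCCCCCCCCCCCOC(=O)CCc1ccc(O)cc1 | target

Total step count: 2
Longest linear sequence: 2 steps (1 + 2 + 3 → 4 → 5)

**Steps most likely to fail**
The route has only two steps, so both are ranked, the riskier first.

Risk 1, step 1. Three processes could erode it:
- insertion in the branched sense, giving the 2-arylpropanoate skeleton;
- acid-initiated oligomerisation of the styrene before the palladium hydride intercepts it;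
- sulfonic-acid-catalysed transfer of the acetyl group from the aryl acetate to hexacosanol, which uses up the alcohol.

The fallback fixes the regiochemistry through an acrylate and uses no strong acid. It sets out from 2, which should be esterified with acrylic acid (TsOH cat., 4-methoxyphenol trace, toluene, reflux, Dean–Stark) to hexacosyl prop-2-enoate F1. Cross-metathesis of F1 with 1 (second-generation Grubbs catalyst, toluene, 40 °C, ethene purged) should then give hexacosyl (E)-3-(4-acetoxyphenyl)prop-2-enoate F2. Hydrogenation of the conjugated alkene (H2 1 atm, 10% Pd/C, THF/EtOAc, rt) leaves both esters untouched and comes back to the route at compound 4.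

Risk 2, step 2. Two processes could erode it:
- competing attack of the amine on the hexacosyl ester, with loss of the C26 alcohol;
- incomplete acyl transfer because the waxy substrate dissolves poorly at room temperature.

The fallback replaces the acyl mask by a benzyl ether, so that unmasking is a hydrogenolysis that cannot touch an alkyl ester. It sets out from 1, which should be saponified with KOH (2.2 equiv, DMSO/H2O, 0 °C to rt) to potassium 4-ethenylphenolate F3. This is alkylated in the same flask with benzyl bromide to 1-(benzyloxy)-4-ethenylbenzene F4. Carbonylation of F4 with 2 and 3 under the conditions of step 1 should give hexacosyl 3-(4-benzyloxyphenyl)propanoate F5; the more electron-rich styrene calls for the lowest workable acid loading. Hydrogenolysis (H2 1 atm, 10% Pd/C, THF/EtOAc, rt) comes back to the route at compound 5.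

**Further compounds**
F1 | step 1 | hexacosyl prop-2-enoate (hexacosyl acrylate) | CCCCCCCCCCCCCCCCCCCCCCCCCCOC(=O)C=C
F2 | step 1 | hexacosyl (E)-3-(4-acetoxyphenyl)prop-2-enoate | CCCCCCCCCCCCCCCCCCCCCCCCCCOC(=O)/C=C/c1ccc(OC(C)=O)cc1
F3 | step 2 | potassium 4-ethenylphenolate | [K+].[O-]c1ccc(C=C)cc1
F4 | step 2 | 1-(benzyloxy)-4-ethenylbenzene (4-benzyloxystyrene) | C=Cc1ccc(OCc2ccccc2)cc1
F5 | step 2 | hexacosyl 3-(4-benzyloxyphenyl)propanoate | CCCCCCCCCCCCCCCCCCCCCCCCCCOC(=O)CCc1ccc(OCc2ccccc2)cc1
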